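**Retrosynthetic overview** (chroman atoms O1–C8a, arene ring C, dihydropyran ring D; benzofuran atoms O1′–C7a′, benzene ring A, furan ring B)
1. Artopetelin C ⇐ its tris(methoxymethyl) ether; the acetals are cleaved last.
2. The tris-MOM ether ⇐ a C5 aryl iodide carrying an O1–C2(Me)2–C3H2–C4H2–Br chain + a benzofuran-2′-yl boronate. One Pd/norbornene (Catellani) operation forms C4–C4a, closing ring D, and the biaryl bond C5–C2′. Enabling feature: C4a of ring C is ortho to C5, the carbon that bears the benzofuran; the other ortho carbon C6 is blocked by the prenyl group; and the C2–C3–C4 chain already hangs from O1 on C8a, meta to C5, so an iodide at C5 steers palladium to C4a–H only.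
3. The aryl iodide ⇐ 5-iodoresorcinol: both oxygens become 1,1-dimethylallyl ethers (Cu-catalysed propargylation, semi-hydrogenation); one vinyl group becomes the CH2CH2Br tether, the other is moved by aromatic Claisen rearrangement to C6 (prenyl), freeing O7.
4. The boronate ⇐ 4,6-dihydroxybenzofuran-3(2H)-one: O6′-prenylation, reduction/dehydration (ring B aromatised), Claisen rearrangement to C7′ (1,1-dimethylallyl), C2′ lithiation–borylation.
5. Ring order: rings A and C are bought, ring B is completed in step 9, ring D is closed last, in step 13.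

Key step: step 13

Remark: the target has no stereocentre, so none has to be set; the four starting materials are assumed to be commercially available.

**Step 1**
Reactants: 1 5-iodobenzene-1,3-diol; 2 3-chloro-3-methylbut-1-yne
Product: 3 1-iodo-3,5-bis[(2-methylbut-3-yn-2-yl)oxy]benzene
Conditions: 2 (2.6 equiv), CuCl2·2H2O (1 mol %), DBU (2.8 equiv), MeCN, 0 °C → rt
Reagents that add atoms: none
Why: Copper-catalysed O-propargylation of phenols with a tertiary propargylic chloride is the standard entry to aryl 1,1-dimethylpropargyl ethers and leaves the aryl iodide untouched.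

**Step 2**
Reactants: 3 1-iodo-3,5-bis[(2-methylbut-3-yn-2-yl)oxy]benzene
Product: 4 1-iodo-3,5-bis[(2-methylbut-3-en-2-yl)oxy]benzene
Conditions: H2 (1 atm), 5% Pd on CaCO3 poisoned with Pb(OAc)2, quinoline, EtOAc, rt, stopped at 2 equiv H2
Reagents that add atoms: none
Why: Lindlar semi-hydrogenation stops at the terminal alkenes, and the poisoned catalyst should not hydrogenolyse the C–I bond at 1 atm.

**Step 3**
Reactants: 4 1-iodo-3,5-bis[(2-methylbut-3-en-2-yl)oxy]benzene
Product: 6 3-[3-iodo-5-(2-methylbut-3-en-2-yloxy)phenoxy]-3-methylbutan-1-ol, via alkylborane 5 (not isolated)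
Conditions: 9-BBN (0.7 equiv), THF, 0 °C → rt; then NaOH (aq), H2O2, 0 °C; recovered 4 is recycled
Reagents that add atoms: hydrogen peroxide, OO
Why: Anti-Markovnikov hydroboration–oxidation with bulky 9-BBN places boron on the terminal carbon next to the quaternary centre; sub-stoichiometric borane desymmetrises 4 statistically, and the mono-alcohol should separate easily from 4 and from the diol.

**Step 4**
Reactants: 6 3-[3-iodo-5-(2-methylbut-3-en-2-yloxy)phenoxy]-3-methylbutan-1-ol
Product: 7 1-[(4-bromo-2-methylbutan-2-yl)oxy]-3-iodo-5-[(2-methylbut-3-en-2-yl)oxy]benzene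
Conditions: CBr4, PPh3, 2,6-lutidine, CH2Cl2, 0 °C
Reagents that add atoms: carbon tetrabromide, BrC(Br)(Br)Br
Why: The Appel reaction converts the primary alcohol to the bromide under buffered, non-acidic conditions that the two tertiary aryl ethers tolerate.

**Step 5**
Reactants: 7 1-[(4-bromo-2-methylbutan-2-yl)oxy]-3-iodo-5-[(2-methylbut-3-en-2-yl)oxy]benzene
Product: 9 5-[(4-bromo-2-methylbutan-2-yl)oxy]-3-iodo-2-(3-methylbut-2-en-1-yl)phenol, via cyclohexadienone 8 (not isolated)
Conditions: PhMe, 120 °C, sealed tube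
Reagents that add atoms: none
Why: Aromatic Claisen rearrangement of the tertiary 1,1-dimethylallyl ether runs at moderate temperature and should deliver the prenyl group to the ortho carbon between oxygen and iodine (the later C6), the site favoured both by the meta halogen (migration towards it) and by the meta alkoxy group (migration para to it), and not to the carbon between the two oxygens.

**Step 6**
Reactants: 9 5-[(4-bromo-2-methylbutan-2-yl)oxy]-3-iodo-2-(3-methylbut-2-en-1-yl)phenol
Product: 10 5-[(4-bromo-2-methylbutan-2-yl)oxy]-1-iodo-3-(methoxymethoxy)-2-(3-methylbut-2-en-1-yl)benzene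
Conditions: MOMCl, i-Pr2NEt, CH2Cl2, 0 °C → rt
Reagents that add atoms: chloromethyl methyl ether, COCCl
Why: Methoxymethyl protection of the phenol (O-alkylation with an α-chloro ether) masks the only acidic site, which would otherwise be O-alkylated by the bromide under the basic key step.

**Step 7**
Reactants: 11 4,6-dihydroxy-1-benzofuran-3(2H)-one; 12 1-bromo-3-methylbut-2-ene
Product: 13 4-hydroxy-6-[(3-methylbut-2-en-1-yl)oxy]-1-benzofuran-3(2H)-one
Conditions: 12 (1.05 equiv), K2CO3 (1.1 equiv), DMF, 0 °C → rt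
Reagents that add atoms: none
Why: Williamson etherification is selective for O6′ because that hydroxyl is the vinylogous acid para to the ketone, while the O4′ hydroxyl is held in a hydrogen bond to C3′=O.

**Step 8**
Reactants: 13 4-hydroxy-6-[(3-methylbut-2-en-1-yl)oxy]-1-benzofuran-3(2H)-one
Product: 14 4-(methoxymethoxy)-6-[(3-methylbut-2-en-1-yl)oxy]-1-benzofuran-3(2H)-one
Conditions: MOMCl, i-Pr2NEt, CH2Cl2, 0 → 40 °C
Reagents that add atoms: chloromethyl methyl ether, COCCl
Why: Methoxymethyl protection of the chelated phenol with an amine base avoids enolising the C2′ methylene.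

**Step 9**
Reactants: 14 4-(methoxymethoxy)-6-[(3-methylbut-2-en-1-yl)oxy]-1-benzofuran-3(2H)-one
Product: 16 4-(methoxymethoxy)-6-[(3-methylbut-2-en-1-yl)oxy]-1-benzofuran, via benzylic alcohol 15 (not isolated)
Conditions: NaBH4, MeOH/THF, 0 °C; then 1 M HCl (aq) to pH 3, rt, 15 min
Reagents that add atoms: none
Why: Hydride reduction of the aryl ketone gives alcohol 15, whose ionisation is assisted by the ortho and para oxygen substituents, so brief mild acid eliminates water and aromatises ring B (reduction–dehydration of a coumaranone to a benzofuran).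

**Step 10**
Reactants: 16 4-(methoxymethoxy)-6-[(3-methylbut-2-en-1-yl)oxy]-1-benzofuran
Product: 18 4-(methoxymethoxy)-7-(2-methylbut-3-en-2-yl)-1-benzofuran-6-ol, via cyclohexadienone 17 (not isolated)
Conditions: PhNEt2, 190 °C, sealed tube, short reaction time
Reagents that add atoms: none
Why: Aromatic Claisen rearrangement of the aryl prenyl ether gives the 1,1-dimethylallyl group; C7′ should be preferred over C5′ because the C6′–C7′ bond has the higher double-bond character (as in 7-allyloxycoumarins and 7-prenyloxychromones, which rearrange to C8) and C5′ is screened by the C4′ acetal, while the para position C3a′ is blocked so no Cope shift can follow.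

**Step 11**
Reactants: 18 4-(methoxymethoxy)-7-(2-methylbut-3-en-2-yl)-1-benzofuran-6-ol
Product: 19 4,6-bis(methoxymethoxy)-7-(2-methylbut-3-en-2-yl)-1-benzofuran
Conditions: NaH, MOMCl, DMF, 0 °C → rt
Reagents that add atoms: chloromethyl methyl ether, COCCl
Why: The hindered phenol next to the tertiary alkyl group is alkylated reliably as its sodium phenoxide (Williamson-type acetal formation).

**Step 12**
Reactants: 19 4,6-bis(methoxymethoxy)-7-(2-methylbut-3-en-2-yl)-1-benzofuran
Product: 21 2-[4,6-bis(methoxymethoxy)-7-(2-methylbut-3-en-2-yl)-1-benzofuran-2-yl]-4,4,5,5-tetramethyl-1,3,2-dioxaborolane, via 2-lithiobenzofuran 20 (not isolated)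
Conditions: n-BuLi (1.1 equiv), THF, −78 °C; then i-PrOBpin, −78 °C → rt; NH4Cl (aq)
Reagents that add atoms: 2-isopropoxy-4,4,5,5-tetramethyl-1,3,2-dioxaborolane, CC(C)OB1OC(C)(C)C(C)(C)O1
Why: C2′–H is the most acidic C–H of a benzofuran, so n-BuLi at −78 °C should lithiate there before directed metalation at C5′ between the two acetals can compete, and the borate ester traps 20 (lithiation–borylation).

**Step 13**
Reactants: 10 5-[(4-bromo-2-methylbutan-2-yl)oxy]-1-iodo-3-(methoxymethoxy)-2-(3-methylbut-2-en-1-yl)benzene; 21 2-[4,6-bis(methoxymethoxy)-7-(2-methylbut-3-en-2-yl)-1-benzofuran-2-yl]-4,4,5,5-tetramethyl-1,3,2-dioxaborolane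
Product: 22 2-[7-(methoxymethoxy)-2,2-dimethyl-6-(3-methylbut-2-en-1-yl)-3,4-dihydro-2H-chromen-5-yl]-4,6-bis(methoxymethoxy)-7-(2-methylbut-3-en-2-yl)-1-benzofuran
Conditions: Pd(OAc)2 (10 mol %), P(2-furyl)3 (20 mol %), norbornene (2 equiv), Cs2CO3 (3 equiv), DME/H2O (10:1), 80 °C, 0.02 M in 10; 21 (1.3 equiv) added over 6 h
Reagents that add atoms: none
Why: Zerovalent palladium inserts into the C5–I bond of 10, norbornene carbopalladation and base-assisted palladation of the only free ortho C–H (C4a–H, since C6 carries the prenyl group) give an aryl–norbornyl palladacycle, and the tethered primary C–Br bond adds oxidatively to give a tetravalent palladium species whose aryl–alkyl reductive elimination forms C4–C4a. With both ortho positions of C5 now substituted, norbornene is expelled by β-carbon elimination, and the 2,6-disubstituted arylpalladium halide is intercepted by transmetalation with 21 and reductive elimination to the C5–C2′ bond. The closest known reaction type is the Catellani ortho-alkylation/ipso-Suzuki coupling of ortho-substituted aryl iodides, including its ring-closing variant in which a bromoalkyl ether meta to iodine delivers chromans. Ring D closes as a six-membered ring by formal 6-exo-tet substitution at the primary carbon (C(sp2)–C(sp3) reductive elimination from a seven-membered palladacycle), helped by the gem-dimethyl group; no stereocentre is formed. Site selectivity (C4a, not C8) is fixed by the position of iodine, because only a C–H ortho to the C–Pd bond can be activated. Chemoselectivity over direct Suzuki coupling should come from fast norbornene insertion, the intramolecular alkylation, dilution and slow addition of 21, and the unactivated prenyl and 1,1-dimethylallyl olefins are poor Heck acceptors.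

**Step 14**
Reactants: 22 2-[7-(methoxymethoxy)-2,2-dimethyl-6-(3-methylbut-2-en-1-yl)-3,4-dihydro-2H-chromen-5-yl]-4,6-bis(methoxymethoxy)-7-(2-methylbut-3-en-2-yl)-1-benzofuran
Product: 23 artopetelin C, 2-[7-hydroxy-2,2-dimethyl-6-(3-methylbut-2-en-1-yl)-3,4-dihydro-2H-chromen-5-yl]-7-(2-methylbut-3-en-2-yl)-1-benzofuran-4,6-diol
Conditions: HCl (cat.), MeOH/THF, 40 °C, monitored closely
Reagents that add atoms: none
Why: Acid-catalysed transacetalisation in methanol removes the three aryl methoxymethyl ethers as dimethoxymethane under conditions mild enough that protonation of the prenyl and 1,1-dimethylallyl olefins, and the cyclisation that would follow, should stay slow.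

**Compound list**
1 | 5-iodobenzene-1,3-diol | Oc1cc(O)cc(I)c1 | starting material
2 | 3-chloro-3-methylbut-1-yne | C#CC(C)(C)Cl | starting material
3 | 1-iodo-3,5-bis[(2-methylbut-3-yn-2-yl)oxy]benzene | C#CC(C)(C)Oc1cc(I)cc(OC(C)(C)C#C)c1 | intermediate
4 | 1-iodo-3,5-bis[(2-methylbut-3-en-2-yl)oxy]benzene | C=CC(C)(C)Oc1cc(I)cc(OC(C)(C)C=C)c1 | intermediate
5 | 9-{3-[3-iodo-5-(2-methylbut-3-en-2-yloxy)phenoxy]-3-methylbutyl}-9-borabicyclo[3.3.1]nonane | C=CC(C)(C)Oc1cc(I)cc(OC(C)(C)CCB2C3CCCC2CCC3)c1 | intermediate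
6 | 3-[3-iodo-5-(2-methylbut-3-en-2-yloxy)phenoxy]-3-methylbutan-1-ol | C=CC(C)(C)Oc1cc(I)cc(OC(C)(C)CCO)c1 | intermediate
7 | 1-[(4-bromo-2-methylbutan-2-yl)oxy]-3-iodo-5-[(2-methylbut-3-en-2-yl)oxy]benzene | C=CC(C)(C)Oc1cc(I)cc(OC(C)(C)CCBr)c1 | intermediate
8 | 3-[(4-bromo-2-methylbutan-2-yl)oxy]-5-iodo-6-(3-methylbut-2-en-1-yl)cyclohexa-2,4-dien-1-one (racemic) | O=C1C=C(OC(C)(C)CCBr)C=C(I)C1CC=C(C)C | intermediate
9 | 5-[(4-bromo-2-methylbutan-2-yl)oxy]-3-iodo-2-(3-methylbut-2-en-1-yl)phenol | CC(C)=CCc1c(O)cc(OC(C)(C)CCBr)cc1I | intermediate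
10 | 5-[(4-bromo-2-methylbutan-2-yl)oxy]-1-iodo-3-(methoxymethoxy)-2-(3-methylbut-2-en-1-yl)benzene | COCOc1cc(OC(C)(C)CCBr)cc(I)c1CC=C(C)C | intermediate
11 | 4,6-dihydroxy-1-benzofuran-3(2H)-one | O=C1COc2cc(O)cc(O)c12 | starting material
12 | 1-bromo-3-methylbut-2-ene | CC(C)=CCBr | starting material
13 | 4-hydroxy-6-[(3-methylbut-2-en-1-yl)oxy]-1-benzofuran-3(2H)-one | CC(C)=CCOc1cc(O)c2C(=O)COc2c1 | intermediate
14 | 4-(methoxymethoxy)-6-[(3-methylbut-2-en-1-yl)oxy]-1-benzofuran-3(2H)-one | COCOc1cc(OCC=C(C)C)cc2OCC(=O)c12 | intermediate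
15 | 4-(methoxymethoxy)-6-[(3-methylbut-2-en-1-yl)oxy]-2,3-dihydro-1-benzofuran-3-ol (racemic) | COCOc1cc(OCC=C(C)C)cc2OCC(O)c12 | intermediate
16 | 4-(methoxymethoxy)-6-[(3-methylbut-2-en-1-yl)oxy]-1-benzofuran | COCOc1cc(OCC=C(C)C)cc2occc12 | intermediate
17 | 4-(methoxymethoxy)-7-(2-methylbut-3-en-2-yl)-1-benzofuran-6(7H)-one (racemic) | O=C1C=C(OCOC)C2=C(OC=C2)C1C(C)(C)C=C | intermediate
18 | 4-(methoxymethoxy)-7-(2-methylbut-3-en-2-yl)-1-benzofuran-6-ol | C=CC(C)(C)c1c(O)cc(OCOC)c2ccoc12 | intermediate
19 | 4,6-bis(methoxymethoxy)-7-(2-methylbut-3-en-2-yl)-1-benzofuran | C=CC(C)(C)c1c(OCOC)cc(OCOC)c2ccoc12 | intermediate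
20 | [4,6-bis(methoxymethoxy)-7-(2-methylbut-3-en-2-yl)-1-benzofuran-2-yl]lithium | C=CC(C)(C)c1c(OCOC)cc(OCOC)c2cc([Li])oc12 | intermediate
21 | 2-[4,6-bis(methoxymethoxy)-7-(2-methylbut-3-en-2-yl)-1-benzofuran-2-yl]-4,4,5,5-tetramethyl-1,3,2-dioxaborolane | C=CC(C)(C)c1c(OCOC)cc(OCOC)c2cc(B3OC(C)(C)C(C)(C)O3)oc12 | intermediate
22 | 2-[7-(methoxymethoxy)-2,2-dimethyl-6-(3-methylbut-2-en-1-yl)-3,4-dihydro-2H-chromen-5-yl]-4,6-bis(methoxymethoxy)-7-(2-methylbut-3-en-2-yl)-1-benzofuran | C=CC(C)(C)c1c(OCOC)cc(OCOC)c2cc(-c3c(CC=C(C)C)c(OCOC)cc4c3CCC(C)(C)O4)oc12 | intermediate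
23 | artopetelin C | C=CC(C)(C)c1c(O)cc(O)c2cc(-c3c(CC=C(C)C)c(O)cc4c3CCC(C)(C)O4)oc12 | target

**Step count and risks**
Total: 14 steps. Longest linear sequence: 8 steps (steps 1–6, 13, 14; the branch 7–12, 13, 14 is equally long).

Most likely to fail:

Step 13. The boronate may couple directly at C5 before the norbornene-relayed C–H alkylation has closed ring D, the 2-benzofuranyl boronate may protodeboronate, or the bromide may alkylate intermolecularly. The fallback separates ring closure from biaryl union. Setting out from 10, the same ring-closing ortho-alkylation would be terminated by ipso-borylation with B2pin2 (Pd(OAc)2, P(2-furyl)3, norbornene, Cs2CO3, DME, 80 °C), a termination mode of this catalysis that needs no sensitive coupling partner, to give 2-[7-(methoxymethoxy)-2,2-dimethyl-6-(3-methylbut-2-en-1-yl)-3,4-dihydro-2H-chromen-5-yl]-4,4,5,5-tetramethyl-1,3,2-dioxaborolane F1. Compound 19 would be lithiated at C2′ (n-BuLi, −78 °C) and quenched with I2 to give 2-iodo-4,6-bis(methoxymethoxy)-7-(2-methylbut-3-en-2-yl)-1-benzofuran F2. A conventional Suzuki–Miyaura coupling of F1 with F2 (Pd(OAc)2, SPhos, K3PO4, PhMe/H2O, 80 °C) would come back to the route at 22.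

Step 10. The allyl unit may migrate to C5′ in place of C7′, or the hindered ortho-(1,1-dimethylallyl)phenol may rearrange further (abnormal Claisen) or add to its own olefin at 190 °C. The fallback moves the rearrangement to the ketone stage. Setting out from 14, heating (PhNEt2, 180 °C) should give 6-hydroxy-4-(methoxymethoxy)-7-(2-methylbut-3-en-2-yl)-1-benzofuran-3(2H)-one F3. There the 4-acylresorcinol pattern steers allyl migration to the carbon between the two ring-bound oxygens, and the product phenol, a vinylogous acid, is a poor nucleophile towards the new olefin. Protection (NaH, MOMCl, DMF) would give 4,6-bis(methoxymethoxy)-7-(2-methylbut-3-en-2-yl)-1-benzofuran-3(2H)-one F4. NaBH4 reduction to 4,6-bis(methoxymethoxy)-7-(2-methylbut-3-en-2-yl)-2,3-dihydro-1-benzofuran-3-ol F5 (not isolated) and mild acid dehydration would come back to the route at 19.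

Step 14. During acetal cleavage the acid may protonate the C6 prenyl group, which then cyclises onto the freed C7 hydroxyl to a second chroman ring, or it may hydrate or cyclise the 1,1-dimethylallyl group. The fallback is a non-protic silyl-transfer deprotection. Setting out from 22, TMSOTf and 2,2′-bipyridyl (CH2Cl2, 0 °C) would exchange the three aryl acetals for silyl ethers to give 2-[2,2-dimethyl-6-(3-methylbut-2-en-1-yl)-7-(trimethylsilyloxy)-3,4-dihydro-2H-chromen-5-yl]-7-(2-methylbut-3-en-2-yl)-4,6-bis(trimethylsilyloxy)-1-benzofuran F6, which neutral aqueous hydrolysis would convert to 23.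

**Further compounds**
F1 | step 13 | 2-[7-(methoxymethoxy)-2,2-dimethyl-6-(3-methylbut-2-en-1-yl)-3,4-dihydro-2H-chromen-5-yl]-4,4,5,5-tetramethyl-1,3,2-dioxaborolane | COCOc1cc2OC(C)(C)CCc2c(B3OC(C)(C)C(C)(C)O3)c1CC=C(C)C
F2 | step 13 | 2-iodo-4,6-bis(methoxymethoxy)-7-(2-methylbut-3-en-2-yl)-1-benzofuran | C=CC(C)(C)c1c(OCOC)cc(OCOC)c2cc(I)oc12
F3 | step 10 | 6-hydroxy-4-(methoxymethoxy)-7-(2-methylbut-3-en-2-yl)-1-benzofuran-3(2H)-one | C=CC(C)(C)c1c(O)cc(OCOC)c2C(=O)COc12
F4 | step 10 | 4,6-bis(methoxymethoxy)-7-(2-methylbut-3-en-2-yl)-1-benzofuran-3(2H)-one | C=CC(C)(C)c1c(OCOC)cc(OCOC)c2C(=O)COc12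
F5 | step 10 | 4,6-bis(methoxymethoxy)-7-(2-methylbut-3-en-2-yl)-2,3-dihydro-1-benzofuran-3-ol (racemic) | C=CC(C)(C)c1c(OCOC)cc(OCOC)c2C(O)COc12
F6 | step 14 | 2-[2,2-dimethyl-6-(3-methylbut-2-en-1-yl)-7-(trimethylsilyloxy)-3,4-dihydro-2H-chromen-5-yl]-7-(2-methylbut-3-en-2-yl)-4,6-bis(trimethylsilyloxy)-1-benzofuran | C=CC(C)(C)c1c(O[Si](C)(C)C)cc(O[Si](C)(C)C)c2cc(-c3c(CC=C(C)C)c(O[Si](C)(C)C)cc4c3CCC(C)(C)O4)oc12
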